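**Retrosynthetic overview**
1. Target ⇐ global desilylation of 30; the three angelates (C3, C8, C6) are put on one at a time by mixed-anhydride esterification as each hydroxyl is unveiled.
2. C6–O ⇐ Rubottom oxidation of a late C5 ketone; C8 ⇐ CBS reduction; C9–C10 bond ⇐ intermolecular boron aldol of ring methyl enone 18 with methacrolein 19 (sets C10).
3. Ring oxygens of 18 ⇐ OsO4 cis-dihydroxylation (C2, C3) of a Δ2-4β-ol, itself from directed epoxidation, selenide opening and selenoxide elimination of a cis-carveol.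
4. Methyl enone side chain ⇐ allylic chlorination of the isopropenyl group of (S)-(+)-carvone, then CH2Cl → CHO → COCH3.
5. Rings: none is built; the only carbocycle is the cyclohexane of (S)-carvone, whose C1 stereocentre relays all ring stereocentres.

**Assumptions.** (i) Locants are those of the target: ring C1 (bears the side chain), C2, C3, C4 (bears CH3), C5, C6; side chain C7 (on C1, carries the exocyclic CH2), C8, C9, C10, C11 (isopropenyl carbon). β = ring face of the C1 side chain, α = the other face. Target = 1S,2S,3S,4R,6R,8S,10R, i.e. 2α-OH, 3α-OAng, 4β-OH, 6α-OAng, 8,10-syn. (ii) (S)-(+)-carvone, angelic acid and methacrolein are bought. (iii) The facial sense of the Ipc2BCl aldol (step 16) is assigned from recalled precedent for methyl ketones and should be confirmed on a model.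

**Step 1**
Reactants: 1 (S)-(+)-carvone
Product: 2 (S)-10-chlorocarvone (C8 chloride)
Conditions: Ca(OCl)2, CO2 (dry ice), CH2Cl2/H2O, 0 °C → rt
Reagents that add atoms: calcium hypochlorite, [Ca+2].[O-]Cl.[O-]Cl (Cl delivered as HOCl, OCl)
Why: Ene-type allylic chlorination by HOCl attacks only the electron-rich isopropenyl alkene (not the enone) and shifts the double bond within the 2-substituted allyl unit; no stereocentre is touched.

**Step 2**
Reactants: 2 (S)-10-chlorocarvone
Product: 3 C8 pivalate of carvone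
Conditions: PivOK, Bu4NI (cat.), DMF, 50 °C
Reagents that add atoms: potassium pivalate, CC(C)(C)C(=O)[O-].[K+]
Why: SN2 displacement of the primary allylic chloride by carboxylate (SN2' gives the same product).

**Step 3**
Reactants: 3 C8 pivalate of carvone
Product: 4 5β-allylic alcohol (cis-carveol series, 1S,5S)
Conditions: NaBH4, CeCl3·7H2O, MeOH, −78 → −20 °C
Reagents that add atoms: none
Why: Luche 1,2-reduction; axial hydride delivery to the half-chair with the C1 substituent equatorial gives the equatorial 5β-OH, cis to the side chain.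

**Step 4**
Reactants: 4 5β-allylic alcohol
Product: 5 3β,4β-epoxy-5β-alcohol
Conditions: VO(acac)2 (2 mol %), t-BuOOH, CH2Cl2, 0 °C → rt
Reagents that add atoms: tert-butyl hydroperoxide, CC(C)(C)OO
Why: Vanadium-catalysed hydroxyl-directed epoxidation touches only the allylic-alcohol alkene and delivers oxygen syn to the 5β-OH, which fixes the C4–O bond on the β face.

**Step 5**
Reactants: 5 3β,4β-epoxy-5β-alcohol
Product: 6 5β-PMB ether of the epoxide
Conditions: NaH, PMBCl, Bu4NI (cat.), DMF, 0 °C → rt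
Reagents that add atoms: 4-methoxybenzyl chloride, COc1ccc(CCl)cc1
Why: Williamson etherification; the alkoxide is syn to the epoxide oxygen, so Payne rearrangement is geometrically impossible.

**Step 6**
Reactants: 6 5β-PMB ether of the epoxide
Product: 7 3α-phenylselanyl-4β-alcohol
Conditions: (PhSe)2, NaBH4, EtOH, rt → 60 °C
Reagents that add atoms: diphenyl diselenide, c1ccc([Se][Se]c2ccccc2)cc1
Why: SN2 epoxide opening by selenolate; trans-diaxial (Fürst–Plattner) attack at the secondary C3 from the α face leaves the tertiary 4β-OH untouched.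

**Step 7**
Reactants: 7 3α-phenylselanyl-4β-alcohol
Product: 9 Δ2-4β-tertiary allylic alcohol, via selenoxide 8 (not isolated)
Conditions: 30% H2O2, pyridine, THF, 0 °C → rt
Reagents that add atoms: none
Why: Selenide oxidation and selenoxide syn-elimination (Sharpless–Lauer epoxide-to-allylic-alcohol sequence); only C2 carries β-hydrogens, so the C2=C3 alkene forms and C4 is unchanged.

**Step 8**
Reactants: 9 Δ2-4β-tertiary allylic alcohol
Product: 10 C8 primary allylic alcohol (8,4β-diol)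
Conditions: DIBAL-H, CH2Cl2, −78 °C; Rochelle salt
Reagents that add atoms: none
Why: Reductive cleavage of the pivalate; PMB ether, alkenes and tertiary alcohol are inert.

**Step 9**
Reactants: 10 C8 primary allylic alcohol
Product: 11 C8 enal
Conditions: MnO2 (activated), CH2Cl2, rt
Reagents that add atoms: none
Why: MnO2 allylic oxidation is selective for the primary allylic alcohol; the tertiary allylic alcohol cannot be oxidised.

**Step 10**
Reactants: 11 C8 enal
Product: 12 C8 methyl carbinol (C8 epimers, about 1:1, both used)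
Conditions: MeMgBr (2.5 equiv), THF, −78 °C
Reagents that add atoms: methylmagnesium bromide, C[Mg]Br
Why: Grignard 1,2-addition to the α-substituted acrolein introduces C9; the C8 configuration is irrelevant because it is oxidised next.

**Step 11**
Reactants: 12 C8 methyl carbinol
Product: 13 methyl enone (C8 ketone)
Conditions: Dess–Martin periodinane, NaHCO3, CH2Cl2, 0 °C → rt
Reagents that add atoms: none
Why: Buffered Dess–Martin oxidation of the secondary allylic alcohol; no chromium, so the tertiary allylic alcohol is not transposed.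

**Step 12**
Reactants: 13 methyl enone
Product: 14 2α,3α,4β-triol
Conditions: OsO4 (2 mol %), NMO (1.2 equiv), acetone/H2O, 0 °C → rt
Reagents that add atoms: N-methylmorpholine N-oxide, C[N+]1([O-])CCOCC1; water, O (with catalytic OsO4, O=[Os](=O)(=O)=O)
Why: Upjohn dihydroxylation; the side-chain alkene is deactivated by conjugation with the C8 ketone, and OsO4 adds to the ring alkene anti to the pseudoaxial allylic 4β-OH and the β substituents at C1 and C5 (Kishi rule), setting C2 and C3 (both α).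

**Step 13**
Reactants: 14 2α,3α,4β-triol
Product: 15 2α-TBS ether
Conditions: TBSOTf (1.05 equiv), 2,6-lutidine, CH2Cl2, −78 °C
Reagents that add atoms: tert-butyldimethylsilyl triflate, CC(C)(C)[Si](C)(C)OS(=O)(=O)C(F)(F)F
Why: Kinetic silylation of the equatorial C2–OH; the C3–OH is axial and neopentylic and the C4–OH is tertiary, and the non-nucleophilic base spares the vinyl ketone.

**Step 14**
Reactants: 15 2α-TBS ether; 16 angelic acid
Product: 17 3α-angelate
Conditions: 16, 2,4,6-Cl3C6H2COCl, Et3N, toluene, rt; then 15, 80 °C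
Reagents that add atoms: none
Why: Yamaguchi-type mixed-anhydride esterification of the hindered axial alcohol, run without DMAP to avoid Z→E isomerisation to the tiglate.

**Step 15**
Reactants: 17 3α-angelate
Product: 18 4β-TES ether (aldol donor fragment)
Conditions: TESOTf, 2,6-lutidine, CH2Cl2, 0 °C
Reagents that add atoms: triethylsilyl triflate, CC[Si](CC)(CC)OS(=O)(=O)C(F)(F)F
Why: Silyl triflate silylation of the tertiary alcohol removes the last free OH before enolate chemistry.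

**Step 16** (key fragment coupling)
Reactants: 18 4β-TES ether; 19 methacrolein
Product: 21 (10R)-aldol adduct, via boron enolate 20 (not isolated)
Conditions: (−)-Ipc2BCl, Et3N, Et2O, 0 °C; 19, −78 → −20 °C; then MeOH, pH 7 buffer, 30% H2O2, 0 °C
Reagents that add atoms: none
Why: Paterson boron aldol; Ipc2BCl/Et3N enolises only the methyl ketone, and the enol diisopinocampheylborinate is expected to add to the Re face of methacrolein (reagent control, typically moderate) to give 10R, with the minor C10 epimer removed by chromatography.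

**Step 17**
Reactants: 21 (10R)-aldol adduct
Product: 22 10-TBS ether
Conditions: TBSOTf, 2,6-lutidine, CH2Cl2, −78 °C
Reagents that add atoms: tert-butyldimethylsilyl triflate, CC(C)(C)[Si](C)(C)OS(=O)(=O)C(F)(F)F
Why: Low-temperature silylation of the β-hydroxy ketone without elimination; this differentiates C10–O from the C8 oxygen still to come.

**Step 18**
Reactants: 22 10-TBS ether
Product: 23 (8S)-allylic alcohol
Conditions: (R)-Me-CBS (0.5 equiv), BH3·SMe2, THF, −30 °C; MeOH
Reagents that add atoms: none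
Why: Corey–Bakshi–Shibata reduction of the only ketone; with the 1-substituted vinyl group as the large substituent the (R)-catalyst gives 8S (8,10-syn).

**Step 19**
Reactants: 23 (8S)-allylic alcohol; 16 angelic acid
Product: 24 3,8-bis-angelate
Conditions: 16, 2,4,6-Cl3C6H2COCl, Et3N, toluene, rt; then 23, 60 °C
Reagents that add atoms: none
Why: Mixed-anhydride esterification of the only free hydroxyl with retention at C8.

**Step 20**
Reactants: 24 3,8-bis-angelate
Product: 25 5β-alcohol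
Conditions: DDQ, CH2Cl2/pH 7 buffer (10:1), 0 °C
Reagents that add atoms: none
Why: Oxidative PMB cleavage is orthogonal to the silyl ethers, esters and alkenes.

**Step 21**
Reactants: 25 5β-alcohol
Product: 26 C5 ketone
Conditions: Dess–Martin periodinane, NaHCO3, CH2Cl2, rt
Reagents that add atoms: none
Why: Neutral Dess–Martin oxidation of the single free secondary alcohol.

**Step 22**
Reactants: 26 C5 ketone
Product: 27 C5–C6 trimethylsilyl enol ether (used crude)
Conditions: TMSOTf, Et3N, CH2Cl2, −20 → 0 °C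
Reagents that add atoms: trimethylsilyl triflate, C[Si](C)(C)OS(=O)(=O)C(F)(F)F
Why: Soft enolisation; C4 is quaternary, so only C6 can enolise, and the esters are not enolised at this temperature.

**Step 23**
Reactants: 27 C5–C6 trimethylsilyl enol ether
Product: 29 6α-hydroxy ketone, via silyloxy epoxide 28 (not isolated)
Conditions: DMDO (acetone), CH2Cl2, −78 °C; then citric acid, MeOH, 0 °C
Reagents that add atoms: dimethyldioxirane, CC1(C)OO1
Why: Rubottom oxidation; DMDO reacts with the silyl enol ether far faster than with the other alkenes, from the α face anti to the C1 side chain and the axial 4β-OTES, and the equatorial 6α-OH is also the thermodynamic epimer.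

**Step 24**
Reactants: 29 6α-hydroxy ketone; 16 angelic acid
Product: 30 fully protected tris-angelate
Conditions: 16, 2,4,6-Cl3C6H2COCl, Et3N, toluene, rt; then 29, 40 °C
Reagents that add atoms: none
Why: Mixed-anhydride esterification of the reactive α-ketol hydroxyl under mild conditions.

**Step 25**
Reactants: 30 fully protected tris-angelate
Product: 31 target CNP0273696.1
Conditions: HF·pyridine, pyridine, THF, 0 °C → rt
Reagents that add atoms: none
Why: Fluoride-mediated global desilylation (two TBS, one TES) under non-basic conditions, which avoids C3→C2 acyl migration and α-ketol rearrangement.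

**Compound list**
1 | (S)-(+)-carvone | C=C(C)[C@H]1CC=C(C)C(=O)C1 | starting material
2 | (S)-10-chlorocarvone (C8 chloride) | C=C(CCl)[C@H]1CC=C(C)C(=O)C1 | intermediate
3 | C8 pivalate of carvone | C=C(COC(=O)C(C)(C)C)[C@H]1CC=C(C)C(=O)C1 | intermediate
4 | 5β-allylic alcohol, 8-OPiv (1S,5S, cis-carveol series) | C=C(COC(=O)C(C)(C)C)[C@H]1CC=C(C)[C@@H](O)C1 | intermediate
5 | 3β,4β-epoxy-5β-alcohol, 8-OPiv | C=C(COC(=O)C(C)(C)C)[C@H]1C[C@@H]2[C@@](C)(O2)[C@@H](O)C1 | intermediate
6 | 3β,4β-epoxide, 5β-OPMB, 8-OPiv | C=C(COC(=O)C(C)(C)C)[C@H]1C[C@@H]2[C@@](C)(O2)[C@@H](OCc3ccc(OC)cc3)C1 | intermediate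
7 | 3α-phenylselanyl-4β-ol, 5β-OPMB, 8-OPiv | C=C(COC(=O)C(C)(C)C)[C@H]1C[C@H]([Se]c2ccccc2)[C@@](C)(O)[C@@H](OCc2ccc(OC)cc2)C1 | intermediate
8 | selenoxide of 7 (mixture at Se) | C=C(COC(=O)C(C)(C)C)[C@H]1C[C@H]([Se](=O)c2ccccc2)[C@@](C)(O)[C@@H](OCc2ccc(OC)cc2)C1 | intermediate (not isolated)
9 | Δ2-4β-tertiary allylic alcohol, 5β-OPMB, 8-OPiv | C=C(COC(=O)C(C)(C)C)[C@H]1C=C[C@@](C)(O)[C@@H](OCc2ccc(OC)cc2)C1 | intermediate
10 | Δ2-4β,8-diol, 5β-OPMB | C=C(CO)[C@H]1C=C[C@@](C)(O)[C@@H](OCc2ccc(OC)cc2)C1 | intermediate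
11 | C8 enal, Δ2-4β-ol, 5β-OPMB | C=C(C=O)[C@H]1C=C[C@@](C)(O)[C@@H](OCc2ccc(OC)cc2)C1 | intermediate
12 | C8 methyl carbinol (C8 epimers), Δ2-4β-ol, 5β-OPMB | C=C(C(C)O)[C@H]1C=C[C@@](C)(O)[C@@H](OCc2ccc(OC)cc2)C1 | intermediate
13 | methyl enone (C8 ketone), Δ2-4β-ol, 5β-OPMB | C=C(C(C)=O)[C@H]1C=C[C@@](C)(O)[C@@H](OCc2ccc(OC)cc2)C1 | intermediate
14 | 2α,3α,4β-triol, 5β-OPMB, methyl enone | C=C(C(C)=O)[C@H]1[C@H](O)[C@H](O)[C@@](C)(O)[C@@H](OCc2ccc(OC)cc2)C1 | intermediate
15 | 2α-OTBS, 3α,4β-diol, 5β-OPMB, methyl enone | C=C(C(C)=O)[C@H]1[C@H](O[Si](C)(C)C(C)(C)C)[C@H](O)[C@@](C)(O)[C@@H](OCc2ccc(OC)cc2)C1 | intermediate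
16 | angelic acid, (Z)-2-methylbut-2-enoic acid | C/C=C(/C)C(=O)O | starting material
17 | 2α-OTBS, 3α-angelate, 4β-ol, 5β-OPMB, methyl enone | C=C(C(C)=O)[C@H]1[C@H](O[Si](C)(C)C(C)(C)C)[C@H](OC(=O)/C(C)=C\C)[C@@](C)(O)[C@@H](OCc2ccc(OC)cc2)C1 | intermediate
18 | 2α-OTBS, 3α-angelate, 4β-OTES, 5β-OPMB, methyl enone | C=C(C(C)=O)[C@H]1[C@H](O[Si](C)(C)C(C)(C)C)[C@H](OC(=O)/C(C)=C\C)[C@@](C)(O[Si](CC)(CC)CC)[C@@H](OCc2ccc(OC)cc2)C1 | intermediate
19 | methacrolein | C=C(C)C=O | starting material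
20 | enol diisopinocampheylborinate of 18 (C8=C9 enolate) | C=C(OB([C@@H]1C[C@@H]2C[C@H]([C@H]1C)C2(C)C)[C@@H]1C[C@@H]2C[C@H]([C@H]1C)C2(C)C)C(=C)[C@H]3[C@H](O[Si](C)(C)C(C)(C)C)[C@H](OC(=O)/C(C)=C\C)[C@@](C)(O[Si](CC)(CC)CC)[C@@H](OCc4ccc(OC)cc4)C3 | intermediate (not isolated)
21 | (10R)-10-hydroxy-8-ketone (aldol adduct) | C=C(C)[C@H](O)CC(=O)C(=C)[C@H]1[C@H](O[Si](C)(C)C(C)(C)C)[C@H](OC(=O)/C(C)=C\C)[C@@](C)(O[Si](CC)(CC)CC)[C@@H](OCc2ccc(OC)cc2)C1 | intermediate
22 | (10R)-10-OTBS-8-ketone | C=C(C)[C@H](O[Si](C)(C)C(C)(C)C)CC(=O)C(=C)[C@H]1[C@H](O[Si](C)(C)C(C)(C)C)[C@H](OC(=O)/C(C)=C\C)[C@@](C)(O[Si](CC)(CC)CC)[C@@H](OCc2ccc(OC)cc2)C1 | intermediate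
23 | (8S,10R)-8-ol, 10-OTBS | C=C(C)[C@H](O[Si](C)(C)C(C)(C)C)C[C@H](O)C(=C)[C@H]1[C@H](O[Si](C)(C)C(C)(C)C)[C@H](OC(=O)/C(C)=C\C)[C@@](C)(O[Si](CC)(CC)CC)[C@@H](OCc2ccc(OC)cc2)C1 | intermediate
24 | 3,8-bis-angelate, 5β-OPMB | C=C(C)[C@H](O[Si](C)(C)C(C)(C)C)C[C@H](OC(=O)/C(C)=C\C)C(=C)[C@H]1[C@H](O[Si](C)(C)C(C)(C)C)[C@H](OC(=O)/C(C)=C\C)[C@@](C)(O[Si](CC)(CC)CC)[C@@H](OCc2ccc(OC)cc2)C1 | intermediate
25 | 3,8-bis-angelate, 5β-ol | C=C(C)[C@H](O[Si](C)(C)C(C)(C)C)C[C@H](OC(=O)/C(C)=C\C)C(=C)[C@H]1[C@H](O[Si](C)(C)C(C)(C)C)[C@H](OC(=O)/C(C)=C\C)[C@@](C)(O[Si](CC)(CC)CC)[C@@H](O)C1 | intermediate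
26 | 3,8-bis-angelate, C5 ketone | C=C(C)[C@H](O[Si](C)(C)C(C)(C)C)C[C@H](OC(=O)/C(C)=C\C)C(=C)[C@H]1[C@H](O[Si](C)(C)C(C)(C)C)[C@H](OC(=O)/C(C)=C\C)[C@@](C)(O[Si](CC)(CC)CC)C(=O)C1 | intermediate
27 | C5–C6 trimethylsilyl enol ether of 26 | C=C(C)[C@H](O[Si](C)(C)C(C)(C)C)C[C@H](OC(=O)/C(C)=C\C)C(=C)[C@H]1[C@H](O[Si](C)(C)C(C)(C)C)[C@H](OC(=O)/C(C)=C\C)[C@@](C)(O[Si](CC)(CC)CC)C(O[Si](C)(C)C)=C1 | intermediate
28 | 5,6α-epoxide of 27 (5-OTMS) | C=C(C)[C@H](O[Si](C)(C)C(C)(C)C)C[C@H](OC(=O)/C(C)=C\C)C(=C)[C@H]1[C@H](O[Si](C)(C)C(C)(C)C)[C@H](OC(=O)/C(C)=C\C)[C@@](C)(O[Si](CC)(CC)CC)[C@]3(O[Si](C)(C)C)O[C@H]13 | intermediate (not isolated)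
29 | 6α-hydroxy-5-ketone, 3,8-bis-angelate | C=C(C)[C@H](O[Si](C)(C)C(C)(C)C)C[C@H](OC(=O)/C(C)=C\C)C(=C)[C@H]1[C@H](O[Si](C)(C)C(C)(C)C)[C@H](OC(=O)/C(C)=C\C)[C@@](C)(O[Si](CC)(CC)CC)C(=O)[C@@H]1O | intermediate
30 | 3,6,8-tris-angelate, 2-OTBS, 4-OTES, 10-OTBS | C=C(C)[C@H](O[Si](C)(C)C(C)(C)C)C[C@H](OC(=O)/C(C)=C\C)C(=C)[C@H]1[C@H](O[Si](C)(C)C(C)(C)C)[C@H](OC(=O)/C(C)=C\C)[C@@](C)(O[Si](CC)(CC)CC)C(=O)[C@@H]1OC(=O)/C(C)=C\C | intermediate
31 | CNP0273696.1 (1S,2S,3S,4R,6R,8S,10R) | C=C(C)[C@H](O)C[C@H](OC(=O)/C(C)=C\C)C(=C)[C@H]1[C@H](O)[C@H](OC(=O)/C(C)=C\C)[C@@](C)(O)C(=O)[C@@H]1OC(=O)/C(C)=C\C | target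

**Totals**
Total step count: 25. Longest linear sequence: 25 steps (from 1; 16 and 19 are bought).

**Three steps most likely to fail**

Step 12 (chemoselectivity of OsO4 between the ring alkene and the vinyl ketone). The fallback sets out from 13: thiophenol with catalytic Et3N adds to the vinyl ketone only and gives the β-phenylthio ketone F1, which has no side-chain alkene. OsO4 with excess NMO then dihydroxylates the ring alkene from the α face and oxidises sulfur to the sulfone, giving the sulfone triol F2. DBU in CH2Cl2 eliminates benzenesulfinate and regenerates the α-methylene ketone, which brings the route back at 14.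

Step 14 (direct angeloylation of the axial, neopentylic C3–OH). The fallback sets out from 15: DCC coupling with 2-[bis(2,2,2-trifluoroethoxy)phosphoryl]propanoic acid, a small acid that reacts through a ketene-like intermediate, gives the phosphonopropionate ester F3. A Still–Gennari olefination with acetaldehyde (1.0 equiv KHMDS, 18-crown-6, THF, −78 °C, so that only the phosphonate is deprotonated) then builds the Z-2-methylbut-2-enoate on the molecule and returns to the route at 17.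

Step 16 (facial selectivity of the methyl-ketone boron aldol at C10). The fallback sets out from 18: TMSOTf/Et3N gives the 2-silyloxydiene F4. A catalytic asymmetric Mukaiyama aldol with 19 (Corey's N-tosyltryptophan-derived B-butyl oxazaborolidinone, EtCN, −78 °C, catalyst antipode chosen for 10R on a model) gives the silylated aldol F5. Brief citric acid/MeOH removes the trimethylsilyl group and rejoins the route at 21.

**Further compounds**
F1 | step 12 | β-phenylthio ketone from 13 (C7 epimers) | CC(=O)C(CSc1ccccc1)[C@H]1C=C[C@@](C)(O)[C@@H](OCc2ccc(OC)cc2)C1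
F2 | step 12 | β-phenylsulfonyl ketone 2α,3α,4β-triol (C7 epimers) | CC(=O)C(CS(=O)(=O)c1ccccc1)[C@H]1[C@H](O)[C@H](O)[C@@](C)(O)[C@@H](OCc2ccc(OC)cc2)C1
F3 | step 14 | 3α-[2-(bis(2,2,2-trifluoroethoxy)phosphoryl)propanoate] of 15 | C=C(C(C)=O)[C@H]1[C@H](O[Si](C)(C)C(C)(C)C)[C@H](OC(=O)C(C)P(=O)(OCC(F)(F)F)OCC(F)(F)F)[C@@](C)(O)[C@@H](OCc2ccc(OC)cc2)C1
F4 | step 16 | trimethylsilyl dienol ether of 18 | C=C(O[Si](C)(C)C)C(=C)[C@H]1[C@H](O[Si](C)(C)C(C)(C)C)[C@H](OC(=O)/C(C)=C\C)[C@@](C)(O[Si](CC)(CC)CC)[C@@H](OCc2ccc(OC)cc2)C1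
F5 | step 16 | 10-O-trimethylsilyl ether of 21 | C=C(C)[C@H](O[Si](C)(C)C)CC(=O)C(=C)[C@H]1[C@H](O[Si](C)(C)C(C)(C)C)[C@H](OC(=O)/C(C)=C\C)[C@@](C)(O[Si](CC)(CC)CC)[C@@H](OCc2ccc(OC)cc2)C1
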